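Everything rests on closing ring C at the aryl ether bond O1–C8a instead of the usual O1–C2 bond. C8a of ring A lies ortho to the C4 ketone, so a fluorine placed there is displaced by the C2 alkoxide of an open-chain (S)-β-hydroxy ketone in an intramolecular SNAr reaction. In one operation this forms the chromanone ring without touching the C2–O bond, so the stereocentre, set beforehand by copper-catalysed asymmetric conjugate borylation–oxidation of a 2'-fluorochalcone, passes unchanged into the (2S)-flavanone. The precursor is a MOM-protected 1-(2-fluoro-4,6-dioxygenated phenyl)-3-hydroxy-3-chromenylpropan-1-one built from a fluororesorcinol-derived acetophenone and a chromene aldehyde.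

Key step: step 8

Remark: flavanone numbering is used (O1, C2, C3, C4, C4a, C5–C8, C8a; ring A is the benzene ring of the chromanone, ring C its pyranone ring, ring B the benzene ring of the chromene substituent). The ligand enantiomer in step 7 is the one that delivers the (S)-boronate; its mirror image is used if the sense proves opposite.

Step 1
Reactants: 1 3,4-dihydroxybenzaldehyde; 2 3-chloro-3-methylbut-1-yne
Product: 3 3-hydroxy-4-[(2-methylbut-3-yn-2-yl)oxy]benzaldehyde
Conditions: K2CO3 (1.1 equiv), KI, CuI (cat.), DMF, 50 °C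
Reagents that add atoms: none
Why: Copper-catalysed O-propargylation (Williamson-type etherification with a tertiary propargylic chloride) should take place at the 4-OH, which is para to the formyl group, much more acidic than the 3-OH and therefore the phenoxide formed by one equivalent of weak base.

Step 2
Reactants: 3 3-hydroxy-4-[(2-methylbut-3-yn-2-yl)oxy]benzaldehyde
Product: 4 3-(methoxymethoxy)-4-[(2-methylbut-3-yn-2-yl)oxy]benzaldehyde
Conditions: MOMCl, i-Pr2NEt, CH2Cl2, 0 °C → rt
Reagents that add atoms: chloromethyl methyl ether, COCCl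
Why: Standard MOM etherification of a phenol, which masks the hydroxyl ortho to the propargyl ether before the thermal rearrangement.

Step 3
Reactants: 4 3-(methoxymethoxy)-4-[(2-methylbut-3-yn-2-yl)oxy]benzaldehyde
Product: 5 8-(methoxymethoxy)-2,2-dimethyl-2H-chromene-6-carbaldehyde
Conditions: N,N-diethylaniline, 190 °C
Reagents that add atoms: none
Why: Aryl propargyl ether Claisen rearrangement to the only free ortho position, followed by enolisation, 1,5-hydrogen shift and oxa-6π electrocyclisation, is the standard entry to 2,2-dimethyl-2H-chromenes.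

Step 4
Reactants: 6 5-fluorobenzene-1,3-diol
Product: 8 1-(2-fluoro-4,6-dihydroxyphenyl)ethan-1-one, via ketiminium chloride 7 (not isolated)
Conditions: MeCN, ZnCl2, HCl (g), Et2O, 0 °C; then H2O, reflux
Reagents that add atoms: acetonitrile, CC#N (acetyl carbons); water, O (carbonyl oxygen); hydrogen chloride, Cl (chloride of intermediate 7 only)
Why: Hoesch acylation of a resorcinol is expected at the position ortho to fluorine and para to a hydroxyl (as with 5-methylresorcinol), which is less hindered than the carbon between the two hydroxyls, and hydrolysis of the ketiminium salt gives the ketone.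

Step 5
Reactants: 8 1-(2-fluoro-4,6-dihydroxyphenyl)ethan-1-one
Product: 9 1-[2-fluoro-4,6-bis(methoxymethoxy)phenyl]ethan-1-one
Conditions: NaH (2.2 equiv), MOMCl (2.4 equiv), DMF, 0 °C → rt
Reagents that add atoms: chloromethyl methyl ether, COCCl
Why: Williamson-type MOM etherification through the sodium phenoxides also caps the hydrogen-bonded ortho hydroxyl, which must be masked so that it cannot add to the later enone.

Step 6
Reactants: 9 1-[2-fluoro-4,6-bis(methoxymethoxy)phenyl]ethan-1-one; 5 8-(methoxymethoxy)-2,2-dimethyl-2H-chromene-6-carbaldehyde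
Product: 10 (E)-1-[2-fluoro-4,6-bis(methoxymethoxy)phenyl]-3-[8-(methoxymethoxy)-2,2-dimethyl-2H-chromen-6-yl]prop-2-en-1-one
Conditions: KOH, EtOH, 0 °C → rt
Reagents that add atoms: none
Why: Claisen–Schmidt condensation (aldol addition then E1cB dehydration) of a methyl ketone with a non-enolisable aromatic aldehyde should give the E-chalcone, the donor-substituted fluoroarene being slow to undergo intermolecular substitution at this temperature.

Step 7
Reactants: 10 (E)-1-[2-fluoro-4,6-bis(methoxymethoxy)phenyl]-3-[8-(methoxymethoxy)-2,2-dimethyl-2H-chromen-6-yl]prop-2-en-1-one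
Product: 12 (3S)-1-[2-fluoro-4,6-bis(methoxymethoxy)phenyl]-3-hydroxy-3-[8-(methoxymethoxy)-2,2-dimethyl-2H-chromen-6-yl]propan-1-one, via β-boryl ketone 11 (not isolated)
Conditions: B2pin2 (1.1 equiv), CuCl (5 mol %), NaOtBu (10 mol %), (R,S)-Josiphos (5 mol %), MeOH (2 equiv), THF, rt; then NaBO3·4H2O, THF/H2O, rt
Reagents that add atoms: bis(pinacolato)diboron, CC1(C)OB(OC1(C)C)B1OC(C)(C)C(C)(C)O1 (boryl group of intermediate 11 only); sodium perborate, [Na+].[Na+].O[B-]1(O)OO[B-](O)(O)OO1 (hydroxyl oxygen)
Why: Copper-catalysed enantioselective conjugate borylation of the enone sets the β-stereocentre by ligand-controlled face selection of the copper–boryl addition, and perborate oxidation of the C–B bond with retention should give the (S)-aldol without dehydration.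

Step 8
Reactants: 12 (3S)-1-[2-fluoro-4,6-bis(methoxymethoxy)phenyl]-3-hydroxy-3-[8-(methoxymethoxy)-2,2-dimethyl-2H-chromen-6-yl]propan-1-one
Product: 13 (2S)-5,7-bis(methoxymethoxy)-2-[8-(methoxymethoxy)-2,2-dimethyl-2H-chromen-6-yl]-2,3-dihydro-4H-chromen-4-one
Conditions: KHMDS (1.0 equiv), 18-crown-6, THF, −78 → −20 °C; AcOH quench at −20 °C
Reagents that add atoms: none
Why: Deprotonation gives the potassium alkoxide at C2, which adds to the fluorine-bearing C8a to form a Meisenheimer anion delocalised into the ortho C4 carbonyl, and loss of fluoride then makes the O1–C8a bond irreversibly. The closest known reaction type is the intramolecular SNAr O-arylation of o-fluoroaryl ketones used for chromanones, chromones and xanthones. Ring C closes in a 6-exo-trig sense, by ipso attack on an aromatic carbon through a six-membered transition state spanning C2–C3–C4–C4a. No new stereocentre is formed: only the O–H and the aryl C–F bonds are broken, so C2 keeps the configuration set in step 7 and the (S) descriptor of 12 carries over to (2S). The step needs O-arylation to outrun retro-aldol cleavage and E1cB dehydration of the aldolate, and must leave no base that could open the product; this should be secured by the single fluorine ortho to the carbonyl (the MOM ethers at C5 and C7 are meta to C8a and do not load the Meisenheimer anion), a crown-separated alkoxide at low temperature and exactly one equivalent of base.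

Step 9
Reactants: 13 (2S)-5,7-bis(methoxymethoxy)-2-[8-(methoxymethoxy)-2,2-dimethyl-2H-chromen-6-yl]-2,3-dihydro-4H-chromen-4-one
Product: 14 (2S)-5,7-dihydroxy-2-(8-hydroxy-2,2-dimethyl-2H-chromen-6-yl)-2,3-dihydro-4H-chromen-4-one
Conditions: 3 M HCl (aq.), MeOH, 45 °C
Reagents that add atoms: none
Why: Acid-catalysed acetal methanolysis should remove all three MOM ethers under conditions that flavanones and 2,2-dimethylchromenes normally tolerate, and it does not involve the C2 stereocentre.

Compound list
1 | 3,4-dihydroxybenzaldehyde | O=Cc1ccc(O)c(O)c1 | starting material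
2 | 3-chloro-3-methylbut-1-yne | CC(C)(Cl)C#C | starting material
3 | 3-hydroxy-4-[(2-methylbut-3-yn-2-yl)oxy]benzaldehyde | O=Cc1ccc(OC(C)(C)C#C)c(O)c1 | intermediate
4 | 3-(methoxymethoxy)-4-[(2-methylbut-3-yn-2-yl)oxy]benzaldehyde | O=Cc1ccc(OC(C)(C)C#C)c(OCOC)c1 | intermediate
5 | 8-(methoxymethoxy)-2,2-dimethyl-2H-chromene-6-carbaldehyde | CC1(C)C=Cc2cc(C=O)cc(OCOC)c2O1 | intermediate
6 | 5-fluorobenzene-1,3-diol | Oc1cc(O)cc(F)c1 | starting material
7 | 1-(2-fluoro-4,6-dihydroxyphenyl)ethan-1-iminium chloride (not isolated) | CC(=[NH2+])c1c(O)cc(O)cc1F.[Cl-] | intermediate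
8 | 1-(2-fluoro-4,6-dihydroxyphenyl)ethan-1-one | CC(=O)c1c(O)cc(O)cc1F | intermediate
9 | 1-[2-fluoro-4,6-bis(methoxymethoxy)phenyl]ethan-1-one | CC(=O)c1c(OCOC)cc(OCOC)cc1F | intermediate
10 | (E)-1-[2-fluoro-4,6-bis(methoxymethoxy)phenyl]-3-[8-(methoxymethoxy)-2,2-dimethyl-2H-chromen-6-yl]prop-2-en-1-one | COCOc1cc(F)c(C(=O)/C=C/c2cc3C=CC(C)(C)Oc3c(OCOC)c2)c(OCOC)c1 | intermediate
11 | (3S)-1-[2-fluoro-4,6-bis(methoxymethoxy)phenyl]-3-[8-(methoxymethoxy)-2,2-dimethyl-2H-chromen-6-yl]-3-(4,4,5,5-tetramethyl-1,3,2-dioxaborolan-2-yl)propan-1-one (not isolated) | COCOc1cc(F)c(C(=O)C[C@H](B2OC(C)(C)C(C)(C)O2)c3cc4C=CC(C)(C)Oc4c(OCOC)c3)c(OCOC)c1 | intermediate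
12 | (3S)-1-[2-fluoro-4,6-bis(methoxymethoxy)phenyl]-3-hydroxy-3-[8-(methoxymethoxy)-2,2-dimethyl-2H-chromen-6-yl]propan-1-one | COCOc1cc(F)c(C(=O)C[C@H](O)c2cc3C=CC(C)(C)Oc3c(OCOC)c2)c(OCOC)c1 | intermediate
13 | (2S)-5,7-bis(methoxymethoxy)-2-[8-(methoxymethoxy)-2,2-dimethyl-2H-chromen-6-yl]-2,3-dihydro-4H-chromen-4-one | COCOc1cc(OCOC)c2C(=O)C[C@@H](c3cc4C=CC(C)(C)Oc4c(OCOC)c3)Oc2c1 | intermediate
14 | (2S)-5,7-dihydroxy-2-(8-hydroxy-2,2-dimethyl-2H-chromen-6-yl)-2,3-dihydro-4H-chromen-4-one | CC1(C)C=Cc2cc([C@@H]3CC(=O)c4c(O)cc(O)cc4O3)cc(O)c2O1 | target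

Total step count: 9. Longest linear sequence: 7 steps (steps 1, 2, 3, 6, 7, 8, 9).

Steps most likely to fail

Step 8. The potassium aldolate may fragment by retro-aldol cleavage (which would scramble C2 on recombination) or lose hydroxide by E1cB dehydration faster than it attacks C8a. Residual base may also open the product by β-elimination of the phenoxide. The fallback sets out from 12 and comes back at 13, and takes the ketone out of play before the ring is closed. Reduction of 12 with NaBH4 in MeOH at 0 °C should give (3S)-1-[2-fluoro-4,6-bis(methoxymethoxy)phenyl]-3-[8-(methoxymethoxy)-2,2-dimethyl-2H-chromen-6-yl]propane-1,3-diol F1 as a mixture of epimers at C1. This diol can neither enolise nor undergo retro-aldol cleavage. Its dipotassium alkoxide (KOtBu, DMF, 90 °C) should close the same O1–C8a bond by intramolecular SNAr on the non-activated aryl fluoride, a known route to chromans; only the C3 oxygen can reach C8a in a six-membered ring. This gives (2S)-5,7-bis(methoxymethoxy)-2-[8-(methoxymethoxy)-2,2-dimethyl-2H-chromen-6-yl]chroman-4-ol F2. Oxidation of the benzylic alcohol with Dess–Martin periodinane (NaHCO3, CH2Cl2) returns 13.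

Step 7. Facial discrimination may be poor on the twisted, doubly ortho-substituted aryl enone, and the copper–boryl species may also add to the chromene double bond. The fallback sets out from 10 and comes back at 12. Julia–Colonna epoxidation (poly-D-leucine, urea–hydrogen peroxide, DBU, THF) should give the trans epoxy ketone [2-fluoro-4,6-bis(methoxymethoxy)phenyl]{(2S,3R)-3-[8-(methoxymethoxy)-2,2-dimethyl-2H-chromen-6-yl]oxiran-2-yl}methanone F3. Reductive cleavage of the Cα–O bond with SmI2 (THF/MeOH, −90 °C) leaves the Cβ–O bond and its configuration intact and gives 12.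

Step 1. The copper-catalysed etherification may not discriminate cleanly between the two catechol hydroxyls, or may go on to the bis-ether. The fallback sets out from 1 and comes back at 4, and relays the selectivity through a well-behaved benzylation. Benzyl chloride, NaHCO3 and NaI in DMF at 40 °C should give 4-(benzyloxy)-3-hydroxybenzaldehyde F4. MOMCl and i-Pr2NEt then give 4-(benzyloxy)-3-(methoxymethoxy)benzaldehyde F5. Hydrogenolysis (H2, Pd/C, EtOAc) gives 4-hydroxy-3-(methoxymethoxy)benzaldehyde F6. Propargylation of this single phenol with 2 (K2CO3, KI, CuI, acetone, reflux) gives 4.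

Further compounds
F1 | step 8 | (3S)-1-[2-fluoro-4,6-bis(methoxymethoxy)phenyl]-3-[8-(methoxymethoxy)-2,2-dimethyl-2H-chromen-6-yl]propane-1,3-diol (C1 epimers) | COCOc1cc(F)c(C(O)C[C@H](O)c2cc3C=CC(C)(C)Oc3c(OCOC)c2)c(OCOC)c1
F2 | step 8 | (2S)-5,7-bis(methoxymethoxy)-2-[8-(methoxymethoxy)-2,2-dimethyl-2H-chromen-6-yl]chroman-4-ol (C4 epimers) | COCOc1cc(OCOC)c2C(O)C[C@@H](c3cc4C=CC(C)(C)Oc4c(OCOC)c3)Oc2c1
F3 | step 7 | [2-fluoro-4,6-bis(methoxymethoxy)phenyl]{(2S,3R)-3-[8-(methoxymethoxy)-2,2-dimethyl-2H-chromen-6-yl]oxiran-2-yl}methanone | COCOc1cc(F)c(C(=O)[C@H]2O[C@@H]2c3cc4C=CC(C)(C)Oc4c(OCOC)c3)c(OCOC)c1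
F4 | step 1 | 4-(benzyloxy)-3-hydroxybenzaldehyde | O=Cc1ccc(OCc2ccccc2)c(O)c1
F5 | step 1 | 4-(benzyloxy)-3-(methoxymethoxy)benzaldehyde | O=Cc1ccc(OCc2ccccc2)c(OCOC)c1
F6 | step 1 | 4-hydroxy-3-(methoxymethoxy)benzaldehyde | O=Cc1ccc(O)c(OCOC)c1
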